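Early on, complex with one exchanged climbs in both earlier runs, and from 40.0 s it barely moves, so read each run at 60.0 s and ask what becomes of one molecule at each fork.

common to all: starting complex 0.24 M
- violet: incoming ligand 0.086 M; run made earlier
- ochre: incoming ligand 0.30 M; run made earlier
- maple: incoming ligand 0.120 M; time 2.0 min
- birch: incoming ligand 0.192 M; time 2.0 min
- alder: incoming ligand 0.360 M; time 2.0 min

| run | time / s | complex with one exchanged / % | complex with three exchanged / % | starting complex / % |
|---|---|---|---|---|
| violet | 12.0 | 8.3 | 0.9 | 90.6 |
| violet | 25.0 | 12.2 | 0 | 85.7 |
| violet | 40.0 | 15.2 | 0 | 81.3 |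
| violet | 50.0 | 16.4 | 0.4 | 78.1 |
| violet | 60.0 | 16.0 | 0 | 78.7 |
| ochre | 12.0 | 21.0 | 0.3 | 74.8 |
| ochre | 25.0 | 28.1 | 2.4 | 60.9 |
| ochre | 40.0 | 30.5 | 2.4 | 56.6 |
| ochre | 50.0 | 29.2 | 2.6 | 52.7 |
| ochre | 60.0 | 29.4 | 2.4 | 51.3 |

(standard deviation of a reading: 0.5 percentage points)

- what may be going on: starting complex + incoming ligand <-> leaving ligand + complex with one exchanged; complex with one exchanged + incoming ligand <-> leaving ligand + complex with two exchanged; complex with two exchanged + incoming ligand <-> leaving ligand + complex with three exchanged; complex with three exchanged + incoming ligand <-> leaving ligand + complex with four exchanged; 2 incoming ligand -> self-condensation product; complex with one exchanged -> side product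

- amount of complex with one exchanged at the end, in percent of the starting complex charged, for each flask in turn (maple, birch, alder)

Take the main step first. Treat starting complex and complex with one exchanged as a pair in pre-equilibrium; their odds at 60.0 s, divided by the ligand charged, read 2.36 L mol⁻¹ in violet and 1.91 L mol⁻¹ in ochre. Interpolating by charge, and extrapolating past ochre for alder, you get odds of 0.275 in maple, 0.411 in birch and 0.642 in alder. On this step your reckoning puts maple at 21.6%.

Now add what takes material out of the pair. The share outside it at 60.0 s, per ligand charged, reads 0.616 L mol⁻¹ in violet and 0.643 L mol⁻¹ in ochre. Using their mean, your reckoning lowers maple to 19.9% at that time.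

Last, violet's outside share over its complex with one exchanged, per 60.0 s, reads 0.331 min⁻¹. Call this the leak, your estimate of the fraction of complex with one exchanged turning to side product per unit time. The reading also counts the forms beyond the first exchange as leaked, and it divides by the last reading, not by an average over the run. A molecule shuttling within the pair is exposed for its share of the time, so your reckoning lets the pair decay at the leak times that share. Until 2.0 min this gives 18.6% in maple, 23.2% in birch and 26.6% in alder.

The forecast, counting on “a slow drain to side product”, says 19%, 24% and 29%, above your reckoning in each flask .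

Maple, birch and alder give 17.6%, 22.3% and 27.3%, which differ from your reckoning by −1.00 percentage point, −0.90 points and 0.70 points.

    starting complex + incoming ligand ⇌ leaving ligand + complex with one exchanged (K = 2.47, k = 0.107 L mol⁻¹ s⁻¹)
    complex with one exchanged + incoming ligand ⇌ leaving ligand + complex with two exchanged (K = 0.799, k = 0.109 L mol⁻¹ s⁻¹)
    complex with two exchanged + incoming ligand ⇌ leaving ligand + complex with three exchanged (K = 0.820, k = 0.244 L mol⁻¹ s⁻¹)
    complex with three exchanged + incoming ligand ⇌ leaving ligand + complex with four exchanged (K = 1.10, k = 0.565 L mol⁻¹ s⁻¹)
    2 incoming ligand → self-condensation product (k = 0.0334 L mol⁻¹ s⁻¹)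
    complex with one exchanged → side product (k = 0.00530 s⁻¹)

In maple at 2.00 min, complex with one exchanged has a half-life of 2.2 min by loss to side product, shorter than the 7.3 min by the forward rate of the second exchange. Your leak times the mean complex with one exchanged of the second minute makes 6.17% of side product in maple and 7.81% in birch; the flasks gain 6 points and 7.5 points.

The data were computed from invented constants.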